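**Plan**
1. Cuts, in retrosynthetic order: the C3–O ester bond; within the acyl chain, its angelate C–O bond and C1'–C2'; the C7–C11 bond (isopropenyl); C5–C6 of ring B with reconnection of C3–C8 (retro-oxy-Cope); the vinyl–C8 bond; and the two Diels–Alder bonds C1–C10 and C2–C3.
2. Enabling feature: along C8(=O)–C7–C6–C5–C4=C3 the C8 oxygen and the C3/C4 pair (read as an olefin) form a δ,ε-unsaturated ketone, which is the retron of an oxy-Cope shift across C5–C6. The vicinal C8/C9 oxygens of ring B are the carbonyl and ketal carbons of an o-quinone monoketal, whose ring also supplies C3, C4, C5, C10 and both methyl groups.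
3. Forward order: a guaiacol is dearomatised and trapped to give a bicyclo[2.2.2]octenone, whose cyclohexene becomes ring A. A vinyl carbinol is made and the [3,3] shift closes ring B. There follow ring-fusion repair, ring A hydroboration, C7 isopropenylation and C8 reduction, then acylation of C3–OH, semihydrogenation and desilylation.
4. Stereochemistry: a sultam auxiliary fixes the bridgeheads and the cage relays them to C5. C10 is erased as a diosphenol and rebuilt trans, together with C9, by Li/NH3. The C5 methyl steers hydroboration (C3, C4). C7 is set by axial protonation and C8 by LiBH(s-Bu)3. C4' comes from (R)-pent-1-yn-3-ol, and the Z olefins come from angelic acid and a Lindlar semihydrogenation.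

Key step: step 8

Numbering remark: bicycles are numbered C1 (bridgehead next to C2), C2 (carbonyl or carbinol), C3 (ketal), C4 (bridgehead), C5=C6 (olefin, C5 next to C4) and C7–C8 (ethano bridge, C7 next to C1). Decalins carry eremophilane numbers (ring A = C1–C5 and C10, ring B = C5–C10), and β is the face of the C5 methyl. Bicycle C1, C2, C3, C4, C5, C6, C7, C8 become eremophilane C3, C8, C9, C10, C5, C4, C2, C1. The vinyl CH and CH2 become C7 and C6.

Assumption: N-acryloyl-(2R)-bornane-10,2-sultam is taken to react through its s-cis, C=O/SO2-anti conformer on the Cα-re face. If the bias runs the other way, the equally available (2S)-sultam is used and nothing else changes.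

**Step 1**
Reactants: 1 3,4-dimethylphenol
Product: 2 2-bromo-4,5-dimethylphenol
Conditions: Br2 (1.0 equiv), CH2Cl2, 0 °C
Reagents that add atoms: bromine, BrBr
Why: Electrophilic aromatic bromination; the para position is blocked by methyl, so OH directs ortho, and the open C6 site reacts in preference to C2, which is squeezed between OH and methyl.

**Step 2**
Reactants: 2 2-bromo-4,5-dimethylphenol
Product: 3 2-methoxy-4,5-dimethylphenol
Conditions: NaOMe (4 equiv), CuBr (10 mol %), MeOH/DMF, 110 °C; then 1 M HCl
Reagents that add atoms: sodium methoxide, [Na+].[O-]C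
Why: Copper-catalysed Ullmann-type methoxylation of an o-bromophenol is the standard entry to guaiacols and exchanges only the C–Br bond.

**Step 3**
Reactants: 4 (2R)-bornane-10,2-sultam; 5 acryloyl chloride
Product: 7 N-acryloyl-(2R)-bornane-10,2-sultam, via sodium sultamide 6 (not isolated)
Conditions: NaH, toluene, rt; then 5, 0 °C → rt
Reagents that add atoms: none
Why: N-acylation of the sulfonamide anion with an acid chloride is the routine preparation of N-enoyl sultams and creates no stereocentre.

**Step 4**
Reactants: 3 2-methoxy-4,5-dimethylphenol; 7 N-acryloyl-(2R)-bornane-10,2-sultam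
Product: 9 N-[(1R,4S,7S)-3,3-dimethoxy-5,6-dimethyl-2-oxobicyclo[2.2.2]oct-5-ene-7-carbonyl]-(2R)-bornane-10,2-sultam (acyl group on C7 syn to C5=C6), via o-quinone monoketal 8 (not isolated)
Conditions: PhI(OAc)2 (1.1 equiv), 7 (2 equiv), MeOH/CH2Cl2, slow addition of 3, 0 → 40 °C; chromatography, recrystallisation
Reagents that add atoms: methanol, CO
Why: Hypervalent-iodine oxidative dearomatisation in methanol gives monoketal 8, whose Diels–Alder reactions with acrylic dienophiles are ortho- and endo-selective; the sultam screens one face of the acrylamide so that the bridgeheads form as 1R,4S, and the other diastereomer is removed from this crystalline adduct whatever the size of the bias.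

**Step 5**
Reactants: 9 sultam adduct
Product: 10 (1R,4S,7S)-3,3-dimethoxy-5,6-dimethyl-2-oxobicyclo[2.2.2]oct-5-ene-7-carboxylic acid
Conditions: LiOH·H2O, THF/H2O, rt; then 1 M HCl to pH 3
Reagents that add atoms: lithium hydroxide, [Li+].[OH-]
Why: Hydrolytic cleavage of the activated N-acyl sultam releases the acid and the reusable auxiliary; the ketone cannot enolise, and any epimerisation at C7 is irrelevant because that centre disappears next.

**Step 6**
Reactants: 10 keto acid
Product: 12 (1R,4S)-3,3-dimethoxy-5,6-dimethylbicyclo[2.2.2]oct-5-en-2-one, via O-acyl thiohydroxamate 11 (not isolated)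
Conditions: 1-hydroxypyridine-2(1H)-thione, DCC, CH2Cl2, 0 °C, dark; then t-BuSH (20 equiv), hν (tungsten lamp), 10 °C
Reagents that add atoms: none
Why: Barton reductive decarboxylation; a high thiol concentration should trap the secondary C7 radical before it can close onto the hindered tetrasubstituted olefin, so the acrylate has served as a chiral ethylene equivalent.

**Step 7**
Reactants: 12 bicyclic ketone; 13 vinylmagnesium bromide
Product: 14 (1R,2R,4S)-3,3-dimethoxy-5,6-dimethyl-2-vinylbicyclo[2.2.2]oct-5-en-2-ol (vinyl syn to C5=C6)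
Conditions: THF, −78 → 0 °C; aq NH4Cl
Reagents that add atoms: none
Why: Grignard 1,2-addition to a ketone that cannot enolise (bridgehead H on one side, ketal carbon on the other); the reagent enters past the flat sp2 bridge rather than past the inward C–H bonds of the ethano bridge, which places the vinyl group syn to the olefin (2R).

**Step 8**
Reactants: 14 vinyl carbinol
Product: 17 cis-fused (4aS,8aS)-1,1-dimethoxy-4a,5-dimethyl-3,4,4a,7,8,8a-hexahydronaphthalen-2(1H)-one (eremophilane numbering: 8-oxo; 9,9-dimethoxy; 3-ene; 5β-methyl; 10βH), via potassium alkoxide 15 (not isolated), via potassium enolate 16 (not isolated)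
Conditions: KH (1.5 equiv), 18-crown-6 (1.5 equiv), THF, 0 °C → rt; aq NH4Cl, 0 °C
Reagents that add atoms: none
Why: Deprotonation gives alkoxide 15, whose crown-separated oxyanion weakens the adjacent C1–C2 bond (eremophilane C3–C8) and strongly accelerates the [3,3] sigmatropic shift; this is the anionic oxy-Cope rearrangement of 2-vinylbicyclo[2.2.2]oct-5-en-2-ols, a known route to cis-decalins. Ring B closes through a six-centre, boat-like, suprafacial bond formation between the vinyl CH2 (C6) and olefin carbon C5 while C3–C8 opens, and the cyclohexene of the bicycle survives as ring A with its double bond moved to C3=C4. The one new stereocentre, quaternary C5, is fixed by the cage, because the vinyl terminus can reach only the olefin face turned toward the C2–C3 bridge; C6 and C9 therefore end up cis on ring A, and bridgehead C4 is carried over unchanged as C10. The step needs the vinyl group syn to C5=C6, which step 7 secures, and it needs the [3,3] path to win over a [1,3] shift or loss of the vinyl anion, which the rigid, pre-organised 1,5-diene favours. Enolate 16 is regiodefined (C7=C8, with C9 blocked by the ketal) and is simply protonated on work-up.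

**Step 9**
Reactants: 17 cis-decalone ketal
Product: 18 diosphenol 9-hydroxy-4,5β-dimethyl-octala-3,9(10)-dien-8-one
Conditions: 2 M HCl, THF, 45 °C, argon
Reagents that add atoms: water, O
Why: Acid-catalysed ketal hydrolysis; the 1,2-diketone settles as its more substituted conjugated enol, which deliberately removes the cis C10 centre so that it can be rebuilt trans.

**Step 10**
Reactants: 18 diosphenol
Product: 19 9-(triisopropylsilyloxy)-4,5β-dimethyl-octala-3,9(10)-dien-8-one
Conditions: TIPSCl (1.1 equiv), imidazole, DMF, rt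
Reagents that add atoms: triisopropylsilyl chloride, CC(C)[Si](Cl)(C(C)C)C(C)C
Why: O-silylation of the acidic enol; the tetrasubstituted C9=C10 enol is the dominant tautomer of a 3-alkylcyclohexane-1,2-dione, so the silyl group lands on O9.

**Step 11**
Reactants: 19 silyloxy dienone
Product: 21 9-(triisopropylsilyloxy)-4β,5β-dimethyl-octal-9(10)-ene-3α,8ξ-diol (C8 epimers, both used), via organoborane 20 (not isolated)
Conditions: BH3·THF (3 equiv), THF, 0 °C → rt; then NaBO3·4H2O, THF/H2O, rt
Reagents that add atoms: sodium perborate, [Na+].[Na+].O[B-]1(O)OO[B-](O)(O)OO1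
Why: Hydroboration–oxidation; BH3 reduces the enone carbonyl 1,2 and adds syn and anti-Markovnikov to C3=C4 from the α face, opposite the pseudoaxial C5 methyl, which sets 3α-OH and 4α-H (4β-methyl) together, while the tetrasubstituted silyl enol ether is too hindered to react and the mild perborate work-up avoids silyl transfer.

**Step 12**
Reactants: 21 diol
Product: 22 3α-hydroxy-9-(triisopropylsilyloxy)-4β,5β-dimethyl-octal-9(10)-en-8-one
Conditions: MnO2 (activated, excess), CH2Cl2, rt
Reagents that add atoms: none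
Why: Chemoselective allylic oxidation; MnO2 returns both C8 carbinol epimers to the enone and leaves the saturated C3 alcohol alone.

**Step 13**
Reactants: 22 hydroxy enone
Product: 23 3α-(triethylsilyloxy)-9-(triisopropylsilyloxy)-4β,5β-dimethyl-octal-9(10)-en-8-one
Conditions: TESCl, imidazole, CH2Cl2, 0 °C
Reagents that add atoms: triethylsilyl chloride, CC[Si](Cl)(CC)CC
Why: Silyl ether formation; TES can later be removed in the presence of TIPS and shields the alcohol from the palladium step.

**Step 14**
Reactants: 23 bis-silyl enone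
Product: 25 trans-fused 3α-(triethylsilyloxy)-9α-(triisopropylsilyloxy)-4β,5β-dimethyl-10αH-decal-8-one, via lithium enolate 24 (not isolated)
Conditions: Li (2.5 equiv), NH3(l)/THF, t-BuOH (1 equiv), −78 °C; isoprene, then solid NH4Cl
Reagents that add atoms: none
Why: Dissolving-metal (Birch-type) enone reduction; the β-carbon C10 is protonated axially on the α face, the established path from angular-methyl octalones to trans-decalones where catalytic hydrogenation is unreliable, and enolate 24 then takes its proton at C9 so that the bulky OTIPS group lies equatorial (α) and away from the axial C5 methyl, TIPS being chosen because it moves only slowly between neighbouring oxygens.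

**Step 15**
Reactants: 25 trans-decalone; 26 2-bromopropene
Product: 29 3α-(triethylsilyloxy)-9α-(triisopropylsilyloxy)-10αH-eremophil-11-en-8-one (7α-isopropenyl; 7βH), via C7 lithium enolate 27 (not isolated), via lithium dienolate 28 (not isolated)
Conditions: LiN(SiMe3)2 (2.2 equiv), THF, −78 °C; then 26, Pd2(dba)3 (2.5 mol %), P(t-Bu)3 (6 mol %), −78 °C → rt; AcOH/THF, −78 °C
Reagents that add atoms: none
Why: Palladium-catalysed α-alkenylation of a ketone enolate; the kinetic enolate 27 forms at C7 because C9–H is screened by OTIPS, it couples with the alkenylpalladium species made by oxidative addition of 26 to zerovalent palladium, the product rests as dienolate 28, and cold kinetic protonation at C7 on the axial β side gives the unconjugated ketone with the isopropenyl group equatorial (7α), which is also the more stable epimer.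

**Step 16**
Reactants: 29 isopropenyl ketone
Product: 30 3α-(triethylsilyloxy)-9α-(triisopropylsilyloxy)-10αH-eremophil-11-en-8α-ol
Conditions: LiBH(s-Bu)3, THF, −78 °C; then NaBO3·4H2O, THF/H2O, 0 °C
Reagents that add atoms: none
Why: Bulky trialkylborohydride reduction; equatorial approach to the chair ketone flanked by two equatorial groups delivers the axial 8α-alcohol, cis to both neighbours, faster than the α-centres can epimerise.

**Step 17**
Reactants: 30 bis-silyl ether
Product: 31 9α-(triisopropylsilyloxy)-10αH-eremophil-11-ene-3α,8α-diol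
Conditions: PPTS (cat.), MeOH/CH2Cl2, 0 °C
Reagents that add atoms: none
Why: Acid-catalysed methanolysis removes the unhindered TES ether selectively; the TIPS ether and the isopropenyl group are inert under these conditions.

**Step 18**
Reactants: 32 (R)-pent-1-yn-3-ol; 33 angelic acid
Product: 35 (R)-pent-1-yn-3-yl (Z)-2-methylbut-2-enoate, via mixed anhydride 34 (not isolated)
Conditions: 33, 2,4,6-Cl3C6H2COCl, Et3N, toluene, rt; then 32, 75 °C
Reagents that add atoms: none
Why: Yamaguchi esterification without a nucleophilic catalyst is the established way to make angelates without drift to the tiglate, and the carbinol C–O bond is untouched, so the R centre is retained.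

**Step 19**
Reactants: 35 propargylic angelate
Product: 37 (R)-4-[(Z)-2-methylbut-2-enoyloxy]hex-2-ynoic acid, via lithium acetylide 36 (not isolated)
Conditions: LiN(i-Pr)2 (1.0 equiv, added to 35), THF, −78 °C; CO2 (g), −78 → −20 °C; 1 M HCl
Reagents that add atoms: carbon dioxide, O=C=O
Why: Acetylide carboxylation; the sp C–H is by far the most acidic and fastest-exchanging proton, so one equivalent of amide base gives 36 without touching the ester, which has no α-hydrogen, and CO2 traps the anion at carbon.

**Step 20**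
Reactants: 31 diol; 37 alkynoic acid
Product: 39 8α-hydroxy-9α-(triisopropylsilyloxy)-10αH-eremophil-11-en-3α-yl (R)-4-(angeloyloxy)hex-2-ynoate, via O-acylisourea 38 (not isolated)
Conditions: 37 (1.1 equiv), DCC, DMAP (10 mol %), CH2Cl2, −20 → 0 °C
Reagents that add atoms: none
Why: Steglich esterification; the equatorial C3–OH is acylated while the axial C8–OH, wedged between the isopropenyl and OTIPS groups, stays free, and an alkynoic acid has no olefin geometry to lose on activation.

**Step 21**
Reactants: 39 alkynoate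
Product: 40 8α-hydroxy-9α-(triisopropylsilyloxy)-10αH-eremophil-11-en-3α-yl (2Z,4R)-4-(angeloyloxy)hex-2-enoate
Conditions: H2 (1 atm), Pd/CaCO3 poisoned with Pb(OAc)2, quinoline, EtOAc, rt
Reagents that add atoms: none
Why: Lindlar semihydrogenation; syn delivery of H2 to the activated alkyne gives the Z-enoate, and the 1,1-disubstituted and trisubstituted olefins are not reduced on the poisoned catalyst.

**Step 22**
Reactants: 40 silyl ether
Product: 41 CNP0382739.1, (3R,4R,5R,7S,8R,9S,10R)-8,9-dihydroxyeremophil-11-en-3-yl (2Z,4R)-4-[(Z)-2-methylbut-2-enoyloxy]hex-2-enoate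
Conditions: HF·pyridine, pyridine/THF, 0 °C → rt
Reagents that add atoms: none
Why: Fluoride-mediated Si–O cleavage in a buffered medium frees the 9α-hydroxyl and leaves both esters, both Z olefins and the isopropenyl group untouched.

**Compound list**
1 | 3,4-dimethylphenol | Cc1ccc(O)cc1C | starting material
2 | 2-bromo-4,5-dimethylphenol | Cc1cc(O)c(Br)cc1C | intermediate
3 | 2-methoxy-4,5-dimethylphenol | COc1cc(C)c(C)cc1O | intermediate
4 | (2R)-bornane-10,2-sultam | CC1(C)[C@@H]2CC[C@]13CS(=O)(=O)N[C@@H]3C2 | starting material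
5 | acryloyl chloride | C=CC(=O)Cl | starting material
6 | sodium salt of 4 | [Na+].CC1(C)[C@@H]2CC[C@]13CS(=O)(=O)[N-][C@@H]3C2 | intermediate
7 | N-acryloyl-(2R)-bornane-10,2-sultam | CC1(C)[C@@H]2CC[C@]13CS(=O)(=O)N(C(=O)C=C)[C@@H]3C2 | intermediate
8 | 6,6-dimethoxy-3,4-dimethylcyclohexa-2,4-dien-1-one | COC1(OC)C=C(C)C(C)=CC1=O | intermediate
9 | Diels–Alder adduct (1R,4S,7S), N-acyl sultam | CC1(C)[C@@H]2CC[C@]13CS(=O)(=O)N(C(=O)[C@H]4C[C@@H]5C(OC)(OC)C(=O)[C@H]4C(C)=C5C)[C@@H]3C2 | intermediate
10 | (1R,4S,7S)-3,3-dimethoxy-5,6-dimethyl-2-oxobicyclo[2.2.2]oct-5-ene-7-carboxylic acid | OC(=O)[C@H]1C[C@@H]2C(OC)(OC)C(=O)[C@H]1C(C)=C2C | intermediate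
11 | 2-thioxopyridin-1(2H)-yl ester of 10 | O=C(ON1C=CC=CC1=S)[C@H]2C[C@@H]3C(OC)(OC)C(=O)[C@H]2C(C)=C3C | intermediate
12 | (1R,4S)-3,3-dimethoxy-5,6-dimethylbicyclo[2.2.2]oct-5-en-2-one | O=C1C(OC)(OC)[C@H]2CC[C@@H]1C(C)=C2C | intermediate
13 | vinylmagnesium bromide | C=C[Mg]Br | starting material
14 | (1R,2R,4S)-3,3-dimethoxy-5,6-dimethyl-2-vinylbicyclo[2.2.2]oct-5-en-2-ol | C=C[C@]1(O)C(OC)(OC)[C@H]2CC[C@@H]1C(C)=C2C | intermediate
15 | potassium alkoxide of 14 | [K+].C=C[C@]1([O-])C(OC)(OC)[C@H]2CC[C@@H]1C(C)=C2C | intermediate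
16 | potassium C7=C8 enolate of 17 | [K+].C[C@]12CC=C([O-])C(OC)(OC)[C@H]1CCC=C2C | intermediate
17 | cis-fused 9,9-dimethoxy-4,5β-dimethyl-10βH-octal-3-en-8-one | C[C@]12CCC(=O)C(OC)(OC)[C@H]1CCC=C2C | intermediate
18 | 9-hydroxy-4,5β-dimethyl-octala-3,9(10)-dien-8-one | C[C@]12CCC(=O)C(O)=C1CCC=C2C | intermediate
19 | 9-TIPSO-4,5β-dimethyl-octala-3,9(10)-dien-8-one | C[C@]12CCC(=O)C(O[Si](C(C)C)(C(C)C)C(C)C)=C1CCC=C2C | intermediate
20 | 3α-boranyl-8-(boranyloxy) adduct of 19 | C[C@]12CCC(OB)C(O[Si](C(C)C)(C(C)C)C(C)C)=C1CC[C@@H](B)[C@@H]2C | intermediate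
21 | 9-TIPSO-4β,5β-dimethyl-octal-9(10)-ene-3α,8ξ-diol | C[C@]12CCC(O)C(O[Si](C(C)C)(C(C)C)C(C)C)=C1CC[C@@H](O)[C@@H]2C | intermediate
22 | 3α-hydroxy-9-TIPSO-4β,5β-dimethyl-octal-9(10)-en-8-one | C[C@]12CCC(=O)C(O[Si](C(C)C)(C(C)C)C(C)C)=C1CC[C@@H](O)[C@@H]2C | intermediate
23 | 3α-TESO-9-TIPSO-4β,5β-dimethyl-octal-9(10)-en-8-one | C[C@]12CCC(=O)C(O[Si](C(C)C)(C(C)C)C(C)C)=C1CC[C@@H](O[Si](CC)(CC)CC)[C@@H]2C | intermediate
24 | lithium C8=C9 enolate of 25 | [Li+].C[C@]12CCC([O-])=C(O[Si](C(C)C)(C(C)C)C(C)C)[C@@H]1CC[C@@H](O[Si](CC)(CC)CC)[C@@H]2C | intermediate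
25 | trans-fused 3α-TESO-9α-TIPSO-4β,5β-dimethyl-10αH-decal-8-one | C[C@]12CCC(=O)[C@@H](O[Si](C(C)C)(C(C)C)C(C)C)[C@@H]1CC[C@@H](O[Si](CC)(CC)CC)[C@@H]2C | intermediate
26 | 2-bromopropene | CC(Br)=C | starting material
27 | lithium C7=C8 enolate of 25 | [Li+].C[C@]12CC=C([O-])[C@@H](O[Si](C(C)C)(C(C)C)C(C)C)[C@@H]1CC[C@@H](O[Si](CC)(CC)CC)[C@@H]2C | intermediate
28 | lithium dienolate of 29 | [Li+].C[C@]12CC(C(C)=C)=C([O-])[C@@H](O[Si](C(C)C)(C(C)C)C(C)C)[C@@H]1CC[C@@H](O[Si](CC)(CC)CC)[C@@H]2C | intermediate
29 | 3α-TESO-9α-TIPSO-10αH-eremophil-11-en-8-one | C[C@]12C[C@@H](C(C)=C)C(=O)[C@@H](O[Si](C(C)C)(C(C)C)C(C)C)[C@@H]1CC[C@@H](O[Si](CC)(CC)CC)[C@@H]2C | intermediate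
30 | 3α-TESO-9α-TIPSO-10αH-eremophil-11-en-8α-ol | C[C@]12C[C@@H](C(C)=C)[C@@H](O)[C@@H](O[Si](C(C)C)(C(C)C)C(C)C)[C@@H]1CC[C@@H](O[Si](CC)(CC)CC)[C@@H]2C | intermediate
31 | 9α-TIPSO-10αH-eremophil-11-ene-3α,8α-diol | C[C@]12C[C@@H](C(C)=C)[C@@H](O)[C@@H](O[Si](C(C)C)(C(C)C)C(C)C)[C@@H]1CC[C@@H](O)[C@@H]2C | intermediate
32 | (R)-pent-1-yn-3-ol | C#C[C@H](O)CC | starting material
33 | angelic acid | C/C=C(/C)C(=O)O | starting material
34 | angelic 2,4,6-trichlorobenzoic anhydride | C/C=C(/C)C(=O)OC(=O)c1c(Cl)cc(Cl)cc1Cl | intermediate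
35 | (R)-pent-1-yn-3-yl angelate | C#C[C@@H](CC)OC(=O)/C(C)=C\C | intermediate
36 | lithium acetylide of 35 | [Li+].[C-]#C[C@@H](CC)OC(=O)/C(C)=C\C | intermediate
37 | (R)-4-(angeloyloxy)hex-2-ynoic acid | OC(=O)C#C[C@@H](CC)OC(=O)/C(C)=C\C | intermediate
38 | O-acylisourea from 37 and DCC | C(=NC1CCCCC1)(NC1CCCCC1)OC(=O)C#C[C@@H](CC)OC(=O)/C(C)=C\C | intermediate
39 | C3 alkynoate, 8α-OH, 9α-OTIPS | C[C@]12C[C@@H](C(C)=C)[C@@H](O)[C@@H](O[Si](C(C)C)(C(C)C)C(C)C)[C@@H]1CC[C@@H](OC(=O)C#C[C@@H](CC)OC(=O)/C(C)=C\C)[C@@H]2C | intermediate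
40 | C3 (Z)-enoate, 8α-OH, 9α-OTIPS | C[C@]12C[C@@H](C(C)=C)[C@@H](O)[C@@H](O[Si](C(C)C)(C(C)C)C(C)C)[C@@H]1CC[C@@H](OC(=O)/C=C\[C@@H](CC)OC(=O)/C(C)=C\C)[C@@H]2C | intermediate
41 | CNP0382739.1 | C=C(C)[C@@H]1C[C@]2(C)[C@@H](C)[C@H](OC(=O)/C=C\[C@@H](CC)OC(=O)/C(C)=C\C)CC[C@H]2[C@H](O)[C@@H]1O | target

**Step count and risks**

Total step count: 22. Longest linear sequence: 19 steps (1, 2, 4–17, 20–22).

**Step 15 (α-isopropenylation).**
- What may go wrong: sluggish coupling at a secondary enolate carbon beside a crowded ketone, proton exchange that moves the enolate toward C9, and drift of the new olefin into conjugation.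
- Fallback: aldol chemistry replaces cross-coupling, setting out from 25. The kinetic enolate (LiN(i-Pr)2, THF, −78 °C) is transmetalated with ZnCl2 and added to acetone to give the tertiary aldol 7α-(2-hydroxypropan-2-yl)-decal-8-one F6.
- Dehydration with methyl N-(triethylammoniosulfonyl)carbamate in warm toluene gives 29 together with the conjugated 7(11)-en-8-one F7.
- The conjugated isomer is deprotonated at a γ-methyl group with LiN(i-Pr)2 to the same dienolate 28 and quenched with AcOH at −78 °C. Both olefin isomers therefore rejoin the route at 29.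

**Step 6 (decarboxylation).**
- What may go wrong: the C7 radical closes onto the olefin and reopens toward the bridgehead next to the ketone. This homoallyl–cyclopropylcarbinyl rearrangement is driven by an α-keto radical and leads to a bicyclo[3.2.1] skeleton.
- Fallback: the order of events is reversed so that no ketone is present when the radical forms, setting out from 10. Excess vinylmagnesium bromide adds to the magnesium carboxylate of 10 from the olefin face to give the hydroxy acid 2-hydroxy-2-vinyl-7-carboxylic acid F1.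
- This acid is converted with 1-hydroxypyridine-2(1H)-thione and DCC into its O-acyl thiohydroxamate F2, which is photolysed with t-BuSH.
- The rearranged radical would now be unstabilised and more strained, so direct hydrogen transfer should prevail. The sequence rejoins the route at 14.

**Step 11 (hydroboration on the dienone).**
- What may go wrong: incomplete facial discrimination on a not fully rigid bicycle, competing attack of borane on the silyl enol ether, and O-to-O silyl transfer once the C8 carbinol is free.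
- Fallback: the ring fusion is repaired first and the rigid trans-decalin is hydroborated, setting out from 19. Li/NH3 under the conditions of step 14 gives the trans-fused 9α-TIPSO-4,5β-dimethyl-10αH-octal-3-en-8-one F3.
- Excess BH3·THF followed by NaBO3·4H2O gives the 3α,8ξ-diol F4, the axial C5 methyl now blocking the β face completely.
- TESCl/imidazole at −40 °C silylates only the C3 hydroxyl, because C8–OH sits beside OTIPS, and gives the 3α-TESO-8ξ-ol F5.
- Dess–Martin periodinane oxidises C8–OH, and the sequence rejoins the route at 25.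

**Further compounds**
F1 | step 6 | (1R,2R,4S,7S)-2-hydroxy-3,3-dimethoxy-5,6-dimethyl-2-vinylbicyclo[2.2.2]oct-5-ene-7-carboxylic acid | C=C[C@]1(O)C(OC)(OC)[C@H]2C[C@H](C(=O)O)[C@@H]1C(C)=C2C
F2 | step 6 | 2-thioxopyridin-1(2H)-yl ester of F1 | C=C[C@]1(O)C(OC)(OC)[C@H]2C[C@H](C(=O)ON3C=CC=CC3=S)[C@@H]1C(C)=C2C
F3 | step 11 | trans-fused 9α-TIPSO-4,5β-dimethyl-10αH-octal-3-en-8-one | C[C@]12CCC(=O)[C@@H](O[Si](C(C)C)(C(C)C)C(C)C)[C@@H]1CCC=C2C
F4 | step 11 | 9α-TIPSO-4β,5β-dimethyl-10αH-decalin-3α,8ξ-diol | C[C@]12CCC(O)[C@@H](O[Si](C(C)C)(C(C)C)C(C)C)[C@@H]1CC[C@@H](O)[C@@H]2C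
F5 | step 11 | 3α-TESO-9α-TIPSO-4β,5β-dimethyl-10αH-decalin-8ξ-ol | C[C@]12CCC(O)[C@@H](O[Si](C(C)C)(C(C)C)C(C)C)[C@@H]1CC[C@@H](O[Si](CC)(CC)CC)[C@@H]2C
F6 | step 15 | 7α-(2-hydroxypropan-2-yl)-3α-TESO-9α-TIPSO-4β,5β-dimethyl-10αH-decal-8-one | C[C@]12C[C@@H](C(C)(C)O)C(=O)[C@@H](O[Si](C(C)C)(C(C)C)C(C)C)[C@@H]1CC[C@@H](O[Si](CC)(CC)CC)[C@@H]2C
F7 | step 15 | 3α-TESO-9α-TIPSO-10αH-eremophil-7(11)-en-8-one | C[C@]12CC(=C(C)C)C(=O)[C@@H](O[Si](C(C)C)(C(C)C)C(C)C)[C@@H]1CC[C@@H](O[Si](CC)(CC)CC)[C@@H]2C
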